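**Retrosynthetic overview** (labdane numbering; the target is an ent-labdane with a trans-decalin, equatorial C9 chain, equatorial 6-OH and 8-OH, and axial C17)
- C13=C14 is cut by Horner–Wadsworth–Emmons olefination of a C13 methyl ketone. The 6,8-diol goes back to a C6 ketone through the C7=C8 enone, an epoxide anti to C20, reductive C7–O cleavage and electron-transfer reduction of C6.
- C9–C11 goes back to a C9 nitronate and but-3-en-2-one. The nitro group is then removed by a radical reduction that sets C9.
- The plan rests on C9 in ring B, a CH whose three carbon neighbours are C8, C10 and C11. C8 and C10 are the two electrophilic termini on either side of the C6 carbonyl of β-damascone, namely the crotonyl β-carbon and the ring β-carbon.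
- This commercial dienone supplies ring A, C6, C7, C8 and the methyls C17 to C20. The carbon of nitromethane is therefore stitched between the two termini in a [5+1] double Michael annulation (C8–C9, then C9–C10).
- Ring order: ring A is bought, and ring B is the only ring formed (step 1).

Key step: step 1

Assumption: the quinine-derived thiourea is taken to give the (S) configuration at C8, by analogy with its sense of induction on chalcone-type enones. If the sense is the reverse, the quinidine-derived pseudoenantiomer is used and nothing else changes.

**Step 1**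
Reactants: 1 β-damascone; 2 nitromethane
Product: 4 (3S,4R,4aR,8aR)-3,4a,8,8-tetramethyl-4-nitrooctahydronaphthalen-1(2H)-one (trans-fused 9-nitrodecal-6-one; C8 methyl and C9 nitro equatorial), via (S)-gamma-nitro ketone 3 (not isolated)
Conditions: 2 (10 equiv), N-[3,5-bis(trifluoromethyl)phenyl]-N'-[(8α,9S)-6'-methoxycinchonan-9-yl]thiourea (10 mol %), PhMe, rt; evaporate excess 2; then 1,8-diazabicyclo[5.4.0]undec-7-ene (DBU, 0.3 equiv), DMSO, 50 °C
Reagents that add atoms: none
Why: Proposed new method: in stage one the quinuclidine nitrogen of the catalyst deprotonates 2 while the thiourea hydrogen-bonds the C6 carbonyl, and the nitronate adds to C8 of the planar, unhindered crotonyl alkene to form C8–C9 and set C8 as (S) under catalyst control, which is a known type of organocatalytic nitro-Michael addition. In stage two DBU regenerates the nitronate of 3, whose carbon C9 attacks the ring β-carbon C10 in a 6-endo-trig closure of ring B (C5–C6–C7–C8–C9–C10) through a chair-like transition state, and the C5=C6 enolate is then protonated at C5. The closest known reaction types are the double Michael addition of nitromethane to divinyl ketones, which gives 4-nitrocyclohexanones, and the addition of nitroalkanes to β,β-disubstituted enones such as mesityl oxide; neither has been shown for a tetrasubstituted enone terminus twisted out of conjugation. C10 is relayed from C8, because only attack on one face of C10 keeps the C8 methyl equatorial and clear of a 1,3-diaxial contact with C20, while C9 (α to nitro) and C5 (α to the ketone) stay epimerisable under DBU and should settle as equatorial nitro and trans ring fusion. The step needs site selectivity in stage one, secured by the tetrasubstituted, twisted C5=C10 alkene being inert to the mild catalyst system, and it needs ring closure to outrun retro-Michael loss of 2 from C8, secured by removing excess 2 and by an amidine base that forms the nitronate but is too weak to enolise C7. A sub-stoichiometric base keeps neutral 3 and 4 as resting states, so that the exchange of a weakly conjugated π bond for a σ bond, and not the strained nitronate of 4, decides the position of the equilibrium.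

**Step 2**
Reactants: 4 trans-fused 9-nitrodecal-6-one; 5 but-3-en-2-one
Product: 6 trans-fused 9-nitro-9-(3-oxobutyl)decal-6-one (chain axial and anti to C20; nitro equatorial; C8 methyl equatorial)
Conditions: 5 (3 equiv, in portions), DBU (0.3 equiv), MeCN, 0 °C to rt
Reagents that add atoms: none
Why: Nitro-Michael addition, in which C9–H is by far the most acidic site of 4 and its planar nitronate should add to the unsubstituted terminus of 5 on the face anti to the axial C20 methyl; the C9 configuration set here is without consequence because step 3 planarises C9.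

**Step 3**
Reactants: 6 tertiary nitro diketone
Product: 7 14,15-dinor-ent-labdane-6,13-dione (C9 chain equatorial and syn to C20; C8 methyl equatorial)
Conditions: Bu3SnH (3 equiv), AIBN (0.3 equiv), PhMe, 110 °C
Reagents that add atoms: none
Why: Tin hydride radical denitration of a tertiary nitroalkane, in which the stannyl radical adds to a nitro oxygen, C–N scission gives the tertiary C9 radical, and Bu3SnH should deliver hydrogen axially on the face anti to C20, leaving the chain equatorial as in the target while both ketones stay inert.

**Step 4**
Reactants: 7 6,13-diketone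
Product: 8 13,13-ethylenedioxy-14,15-dinor-ent-labdan-6-one
Conditions: ethane-1,2-diol (3 equiv), pyridinium p-toluenesulfonate (PPTS, cat.), PhH, reflux, Dean–Stark
Reagents that add atoms: ethane-1,2-diol, OCCO
Why: Chemoselective acetalisation, in which the open C13 methyl ketone reacts while the C6 carbonyl, wedged between C5 and the axial C19 and C20 methyls, does not, and the mild acid leaves the thermodynamically preferred trans fusion at C5.

**Step 5**
Reactants: 8 keto acetal
Product: 9 6-trimethylsilyloxy-13,13-ethylenedioxy-14,15-dinor-ent-labd-6-ene
Conditions: lithium diisopropylamide (LDA, 1.3 equiv), TMSCl (internal quench), THF, −78 to 0 °C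
Reagents that add atoms: chlorotrimethylsilane, C[Si](C)(C)Cl
Why: Kinetic enolate silylation, in which LDA removes the accessible axial C7–H whereas C5–H is buried between the quaternary carbons C4 and C10, so only the C6=C7 silyl enol ether should form and no stereocentre is touched.

**Step 6**
Reactants: 9 silyl enol ether
Product: 10 13,13-ethylenedioxy-14,15-dinor-ent-labd-7-en-6-one
Conditions: Pd(OAc)2 (1.05 equiv), MeCN, rt to 40 °C
Reagents that add atoms: none
Why: Saegusa–Ito oxidation, in which a divalent palladium enolate at C7 undergoes syn β-hydride elimination of C8–H to give the C7=C8 enone; this erases C8, whose relay task is finished, and leaves C5, C9 and C10 unchanged.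

**Step 7**
Reactants: 10 enone
Product: 11 7,8-epoxy-13,13-ethylenedioxy-14,15-dinor-ent-labdan-6-one (epoxide oxygen anti to C20)
Conditions: 30% aq H2O2, NaOH (cat.), MeOH, 0 °C to rt
Reagents that add atoms: hydrogen peroxide, OO
Why: Weitz–Scheffer nucleophilic epoxidation, in which hydroperoxide should add to C8 on the face away from the axial C20 methyl and the C9 chain and the enolate then closes on oxygen, which sets the C8–O bond anti to C20; the acetal is stable to base.

**Step 8**
Reactants: 11 epoxy ketone
Product: 12 8-hydroxy-13,13-ethylenedioxy-14,15-dinor-ent-labdan-6-one (8-OH equatorial; C17 axial and syn to C20)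
Conditions: SmI2 (2.5 equiv), THF/MeOH, −90 °C
Reagents that add atoms: none
Why: SmI2 reduction of an α,β-epoxy ketone, in which two single-electron transfers cleave the C7–O bond α to the carbonyl and MeOH protonates the samarium enolate in the cold before β-elimination can occur; the C8–O bond is not touched, so C8 keeps its configuration.

**Step 9**
Reactants: 12 β-hydroxy ketone
Product: 13 13,13-ethylenedioxy-14,15-dinor-ent-labdane-6,8-diol (both hydroxyls equatorial)
Conditions: SmI2 (excess), H2O, Et3N, THF, rt
Reagents that add atoms: none
Why: Electron-transfer ketone reduction with SmI2–water–amine, in which the ketyl and organosamarium intermediates hold the bulky O–Sm group equatorial, away from the three syn-axial methyls C17, C19 and C20, and carbon is protonated axially to give the thermodynamically favoured equatorial 6-OH; hydride reagents would instead attack the open face and give the axial alcohol.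

**Step 10**
Reactants: 13 diol acetal
Product: 14 6,8-dihydroxy-14,15-dinor-ent-labdan-13-one
Conditions: PPTS (cat.), acetone/H2O (10:1), 45 °C
Reagents that add atoms: water, O
Why: Mild acid-catalysed acetal hydrolysis, in which the aqueous medium keeps the 8-hydroxy ketone from dehydrating to a cyclic enol ether and PPTS is too weak an acid to ionise the tertiary C8 alcohol.

**Step 11**
Reactants: 14 dihydroxy ketone; 15 trimethyl phosphonoacetate
Product: 16 methyl (E)-5-[(1S,2S,4R,4aR,8aR)-2,4-dihydroxy-2,5,5,8a-tetramethyldecahydronaphthalen-1-yl]-3-methylpent-2-enoate (target)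
Conditions: 15 (4 equiv), NaH (3.8 equiv), THF, 0 °C; then 14, rt to 50 °C
Reagents that add atoms: none
Why: Horner–Wadsworth–Emmons olefination of a methyl ketone, in which reversible addition of the stabilised phosphonate anion should favour the E enoate with the C12 chain trans to the ester, the minor Z isomer being removable by chromatography; the pre-formed anion, free of excess NaH, is too weak a base to deprotonate the hydroxyls, which holds back oxa-Michael closure of 8-OH on C13.

**Compound list**
1 | β-damascone, (E)-1-(2,6,6-trimethylcyclohex-1-en-1-yl)but-2-en-1-one | C/C=C/C(=O)C1=C(C)CCCC1(C)C | starting material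
2 | nitromethane | C[N+](=O)[O-] | starting material
3 | (S)-3-methyl-4-nitro-1-(2,6,6-trimethylcyclohex-1-en-1-yl)butan-1-one | [O-][N+](=O)C[C@@H](C)CC(=O)C1=C(C)CCCC1(C)C | intermediate
4 | (3S,4R,4aR,8aR)-3,4a,8,8-tetramethyl-4-nitrooctahydronaphthalen-1(2H)-one | [O-][N+](=O)[C@H]1[C@]2(C)CCCC(C)(C)[C@H]2C(=O)C[C@@H]1C | intermediate
5 | but-3-en-2-one | C=CC(C)=O | starting material
6 | trans-fused 9-nitro-9-(3-oxobutyl)decal-6-one, chain axial, nitro equatorial | CC(=O)CC[C@]1([N+](=O)[O-])[C@]2(C)CCCC(C)(C)[C@H]2C(=O)C[C@@H]1C | intermediate
7 | 14,15-dinor-ent-labdane-6,13-dione | CC(=O)CC[C@H]1[C@]2(C)CCCC(C)(C)[C@H]2C(=O)C[C@@H]1C | intermediate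
8 | 13,13-ethylenedioxy-14,15-dinor-ent-labdan-6-one | CC1(CC[C@H]2[C@]3(C)CCCC(C)(C)[C@H]3C(=O)C[C@@H]2C)OCCO1 | intermediate
9 | 6-trimethylsilyloxy-13,13-ethylenedioxy-14,15-dinor-ent-labd-6-ene | CC1(CC[C@H]2[C@]3(C)CCCC(C)(C)[C@H]3C(O[Si](C)(C)C)=C[C@@H]2C)OCCO1 | intermediate
10 | 13,13-ethylenedioxy-14,15-dinor-ent-labd-7-en-6-one | CC1(CC[C@H]2[C@]3(C)CCCC(C)(C)[C@H]3C(=O)C=C2C)OCCO1 | intermediate
11 | 7,8-epoxy-13,13-ethylenedioxy-14,15-dinor-ent-labdan-6-one, oxygen anti to C20 | CC1(CC[C@H]2[C@]3(C)CCCC(C)(C)[C@H]3C(=O)[C@@H]4O[C@@]42C)OCCO1 | intermediate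
12 | 8-hydroxy-13,13-ethylenedioxy-14,15-dinor-ent-labdan-6-one | CC1(CC[C@H]2[C@]3(C)CCCC(C)(C)[C@H]3C(=O)C[C@]2(C)O)OCCO1 | intermediate
13 | 13,13-ethylenedioxy-14,15-dinor-ent-labdane-6,8-diol, both OH equatorial | CC1(CC[C@H]2[C@]3(C)CCCC(C)(C)[C@H]3[C@H](O)C[C@]2(C)O)OCCO1 | intermediate
14 | 6,8-dihydroxy-14,15-dinor-ent-labdan-13-one | CC(=O)CC[C@H]1[C@]2(C)CCCC(C)(C)[C@H]2[C@H](O)C[C@]1(C)O | intermediate
15 | trimethyl phosphonoacetate | COC(=O)CP(=O)(OC)OC | starting material
16 | methyl (E)-5-[(1S,2S,4R,4aR,8aR)-2,4-dihydroxy-2,5,5,8a-tetramethyldecahydronaphthalen-1-yl]-3-methylpent-2-enoate | COC(=O)/C=C(\C)CC[C@H]1[C@]2(C)CCCC(C)(C)[C@H]2[C@H](O)C[C@]1(C)O | target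

**Total step count:** 11. **Longest linear sequence:** 11 (1 to 16).

**Steps most likely to fail**

**Step 1.**
- What may go wrong: the nitronate may fail to close onto the crowded, twisted C10 terminus, or retro-Michael loss of nitromethane from C8 may compete and erode the enantiopurity.
- Fallback idea (known chemistry, sets out from 1, returns at 7): C9 is brought in as the γ-carbon of an allylsilane, and C9–C10 is made under Lewis-acid activation. This gives C10 tertiary cationic character and does not depend on a reversible anionic equilibrium.
- Boronate: propargyltrimethylsilane is hydroborated with pinacolborane (Cp2Zr(H)Cl cat.) to (E)-3-(trimethylsilyl)prop-1-enylboronic acid pinacol ester F1.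
- C8–C9 bond: Hayashi–Miyaura addition of F1 to the crotonyl alkene of 1 is run with [Rh(OH)(cod)]2 in dioxane/H2O, the BINAP enantiomer being chosen for the (S) centre. It should give (S,E)-3-methyl-6-(trimethylsilyl)-1-(2,6,6-trimethylcyclohex-1-en-1-yl)hex-4-en-1-one F2.
- C9–C10 bond: intramolecular Hosomi–Sakurai addition (TiCl4, CH2Cl2, −78 °C) through the chair with equatorial C8 methyl, followed by base equilibration of C5, should give the trans-fused 9-vinyldecal-6-one F3.
- Return to the route: cross metathesis of F3 with 5 (second-generation Hoveyda–Grubbs catalyst, CH2Cl2, reflux) should give the 9-[(E)-3-oxobut-1-enyl]decal-6-one F4. Hydrogenation (H2, Pd/C, EtOAc) then gives 7.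

**Step 2.**
- What may go wrong: bimolecular addition at a nitronate flanked by the quaternary C10 may be slow and reversible, with base-induced polymerisation of 5 outrunning it.
- Fallback idea (sets out from 3, isolated after stage one of step 1, returns at 6): the order of bond formation is changed, so that C9–C11 is made while C9 is still an unhindered primary nitro carbon.
- C9–C11 bond: 3 and 5 (1 equiv) with Et3N (0.1 equiv) in MeCN at 0 °C should give (3S)-3-methyl-4-nitro-1-(2,6,6-trimethylcyclohex-1-en-1-yl)octane-1,7-dione F5 as a mixture of C9 epimers.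
- Ring closure: F5 is closed with DBU in DMSO as in stage two of step 1. The crowded C9–C10 bond is then formed intramolecularly, giving 6.
- The C9 epimer of the tertiary nitro diketone F6, if formed alongside, is carried through step 3 with it, since both give the same C9 radical and hence 7.

**Step 6.**
- What may go wrong: the syn β-hydride elimination may be hampered, because the only C8–H lies on the face shielded by C19 and C20. Protodesilylation back to the ketone could then take over.
- Fallback (sets out from 9, returns at 10): the syn elimination is replaced by an anti elimination.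
- Bromination: NBS with NaHCO3 in THF at 0 °C should brominate 9 axially on the open face to the axial 7-bromo-6-ketone F7.
- Elimination: the C7–Br bond of F7 is antiperiplanar to the axial C8–H, so E2 dehydrobromination (LiBr, Li2CO3, DMF, 120 °C) should give 10.

**Further compounds**
F1 | step 1 | (E)-trimethyl[3-(4,4,5,5-tetramethyl-1,3,2-dioxaborolan-2-yl)prop-2-en-1-yl]silane | C[Si](C)(C)C/C=C/B1OC(C)(C)C(C)(C)O1
F2 | step 1 | (S,E)-3-methyl-6-(trimethylsilyl)-1-(2,6,6-trimethylcyclohex-1-en-1-yl)hex-4-en-1-one | C[Si](C)(C)C/C=C/[C@@H](C)CC(=O)C1=C(C)CCCC1(C)C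
F3 | step 1 | trans-fused 4,4,8,10-tetramethyl-9-vinyldecal-6-one, vinyl and C8 methyl equatorial | C=C[C@H]1[C@]2(C)CCCC(C)(C)[C@H]2C(=O)C[C@@H]1C
F4 | step 1 | trans-fused 9-[(E)-3-oxobut-1-enyl]-4,4,8,10-tetramethyldecal-6-one | CC(=O)/C=C/[C@H]1[C@]2(C)CCCC(C)(C)[C@H]2C(=O)C[C@@H]1C
F5 | step 2 | (3S)-3-methyl-4-nitro-1-(2,6,6-trimethylcyclohex-1-en-1-yl)octane-1,7-dione, epimers at the nitro carbon | CC(=O)CCC([N+](=O)[O-])[C@@H](C)CC(=O)C1=C(C)CCCC1(C)C
F6 | step 2 | C9 epimer of 6, chain equatorial, nitro axial | CC(=O)CC[C@@]1([N+](=O)[O-])[C@]2(C)CCCC(C)(C)[C@H]2C(=O)C[C@@H]1C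
F7 | step 6 | 7-bromo-13,13-ethylenedioxy-14,15-dinor-ent-labdan-6-one, bromine axial and anti to C20 | CC1(CC[C@H]2[C@]3(C)CCCC(C)(C)[C@H]3C(=O)[C@H](Br)[C@@H]2C)OCCO1
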